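**Plan**
1. Retrosynthesis: first remove the eight benzyl groups and the C3–C4 saturation of the upper flavan; then cut the interflavan bond C4(upper)–C8(lower) into an alkenyl triflate and an 8-metalated catechin ether; last, in the lower unit, cut O1–C2 and C3–C4 of ring C together, with the C3 hydroxyl masked as a silanol.
2. Enabling feature: in the lower unit the phenol oxygen O1 on C8a of ring A stands ortho to the benzylic carbon C4 on C4a, so O1–C8a–C4a–C4 of a salicyl alcohol is a latent ortho-quinone methide (a 4π heterodiene).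
3. Forward, lower unit: the quinone methide of a phloroglucinol dibenzyl ether and an (E)-styryl silanol close ring C in one [4+2] step; Tamao oxidation, C8 bromination and 3-O-benzylation follow.
4. Forward, upper unit and union: a chromone is arylated at C2 by asymmetric conjugate addition and converted into its enol triflate; Negishi coupling joins C4 to C8; one hydrogenation saturates C3=C4 and removes all benzyl groups.
5. Stereochemistry: lower C2/C3 trans from the (E)-alkene, absolute sense from a chiral phosphoric acid; C3–O by retentive C–Si oxidation; upper C2 from the chiral palladium catalyst; upper C4 by hydrogen delivery anti to the C2 aryl group (2,4-cis).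

Key step: step 5

Remark: the target is read as a (2S,4S), 2,4-cis 3',4',7-trihydroxyflavan joined from C4 to C8 of (2R,3S)-catechin.
Assumption: the sense of induction of (R)-t-BuPyOx (step 10) is taken by analogy with related substrates; the configuration is to be checked at 16, and the mirror-image catalyst is used if the check requires it. Step 5 is written for the TRIP enantiomer that gives (2R,3S)-9, with the configuration to be checked at 10.

**Route**

Step 1
Reactants: 1 2,4,6-trihydroxybenzaldehyde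
Product: 2 4,6-bis(benzyloxy)-2-hydroxybenzaldehyde
Conditions: BnBr (2.1 equiv), K2CO3, DMF, 0 °C → rt
Reagents that add atoms: benzyl bromide, BrCc1ccccc1
Why: Williamson etherification takes the para hydroxyl and one ortho hydroxyl, while the second ortho hydroxyl, held in a hydrogen bond to the formyl oxygen, is the least nucleophilic and should stay free.

Step 2
Reactants: 2 4,6-bis(benzyloxy)-2-hydroxybenzaldehyde
Product: 3 3,5-bis(benzyloxy)-2-(hydroxymethyl)phenol
Conditions: NaBH4, THF–MeOH, 0 °C; neutral work-up, used at once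
Reagents that add atoms: none
Why: Borohydride reduction of the aldehyde is chemoselective, and the easily ionised electron-rich salicyl alcohol is kept cold and neutral and carried on without storage.

Step 3
Reactants: 4 3,4-bis(benzyloxy)benzaldehyde
Product: 5 1,2-bis(benzyloxy)-4-ethynylbenzene
Conditions: dimethyl (1-diazo-2-oxopropyl)phosphonate, K2CO3, MeOH, rt
Reagents that add atoms: dimethyl (1-diazo-2-oxopropyl)phosphonate, COP(=O)(OC)C(=[N+]=[N-])C(C)=O
Why: Seyferth–Gilbert homologation in the Ohira–Bestmann variant converts a non-enolisable aryl aldehyde into the terminal alkyne under mild base that leaves benzyl ethers untouched.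

Step 4
Reactants: 5 1,2-bis(benzyloxy)-4-ethynylbenzene
Product: 7 (E)-[2-[3,4-bis(benzyloxy)phenyl]ethenyl]diisopropylsilanol, via chlorosilane 6 (not isolated)
Conditions: iPr2SiHCl, Pt2[(CH2=CHSiMe2)2O]3 (0.5 mol%), P(t-Bu)3 (1 mol%), THF, rt; then aq NaHCO3, Et2O, 0 °C
Reagents that add atoms: chlorodiisopropylsilane, CC(C)[SiH](Cl)C(C)C; water, O
Why: Platinum-catalysed syn hydrosilylation of a terminal aryl alkyne places silicon on the terminal carbon to give the (E)-alkenylsilane, and buffered hydrolysis of Si–Cl gives a hindered silanol that does not condense to the disiloxane.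

Step 5
Reactants: 3 3,5-bis(benzyloxy)-2-(hydroxymethyl)phenol; 7 (E)-[2-[3,4-bis(benzyloxy)phenyl]ethenyl]diisopropylsilanol
Product: 9 [(2R,3S)-5,7-bis(benzyloxy)-2-[3,4-bis(benzyloxy)phenyl]-3,4-dihydro-2H-chromen-3-yl]diisopropylsilanol, via ortho-quinone methide 8 (not isolated)
Conditions: TRIP [3,3'-bis(2,4,6-triisopropylphenyl)-1,1'-binaphthyl-2,2'-diyl hydrogen phosphate] (10 mol%, whichever enantiomer gives 2R,3S), 4 Å MS, toluene, 40 °C, slow addition of 3 to 7 (1.5 equiv)
Reagents that add atoms: none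
Why: Proposed new method: the phosphoric acid dehydrates 3 to the ortho-quinone methide 8 (heterodiene O1=C8a–C4a=C4H2), binds its oxygen through P–OH and the silanol of 7 through P=O, and the (E)-alkene then adds in an asynchronous inverse-electron-demand hetero-Diels–Alder reaction in which the C3–C4 bond leads and the O1–C2 bond follows. The closest known reaction types are the [4+2] cycloadditions of ortho-quinone methides with β-substituted electron-rich styrenes (trans-2-aryl-3-substituted chromans) and the chiral phosphoric acid-catalysed cycloadditions of ortho-quinone methides with alkenes that carry an OH or NH donor; the vinylsilanol dienophile and enantiocontrol at an unsubstituted methide carbon are the untested elements. Ring C closes as the six-membered ring of this intermolecular [4+2] cycloaddition (4π heterodiene, 2π alkene, suprafacial on the alkene). C2 and C3 arise together: their trans relation is fixed by the (E) geometry of 7 because both bonds form on one alkene face, and their absolute configuration (2R,3S) by the chiral phosphate, which holds the silanol-bound alkene with one face toward C4. The step needs regioselectivity (C4 to the silicon-bearing carbon, O1 to the benzylic carbon), secured because this orientation puts the developing positive charge on the carbon stabilised by the 3,4-bis(benzyloxy)phenyl ring and by the β-silicon effect, and it needs a single quinone methide, secured because only the phenol oxygen ortho to the hydroxymethyl carbon is free while the other two oxygens of ring A are benzyl ethers. Slow addition of 3 keeps the methide dilute so that cycloaddition should outrun its self-condensation.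

Step 6
Reactants: 9 [(2R,3S)-5,7-bis(benzyloxy)-2-[3,4-bis(benzyloxy)phenyl]-3,4-dihydro-2H-chromen-3-yl]diisopropylsilanol
Product: 10 (2R,3S)-5,7-bis(benzyloxy)-2-[3,4-bis(benzyloxy)phenyl]chroman-3-ol (5,7,3',4'-tetra-O-benzyl-(+)-catechin)
Conditions: KF, KHCO3, 30% H2O2, THF–MeOH, 50 °C
Reagents that add atoms: hydrogen peroxide, OO
Why: Tamao–Fleming oxidation (fluoride-assisted peroxide attack at silicon, then 1,2-shift of C3 from silicon to oxygen with retention) should give the 3S alcohol, and benzyl ethers and the electron-rich rings are inert to basic peroxide.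

Step 7
Reactants: 10 (2R,3S)-5,7-bis(benzyloxy)-2-[3,4-bis(benzyloxy)phenyl]chroman-3-ol
Product: 11 (2R,3S)-5,7-bis(benzyloxy)-2-[3,4-bis(benzyloxy)phenyl]-8-bromochroman-3-ol
Conditions: NBS, CH2Cl2, −78 °C → 0 °C
Reagents that add atoms: N-bromosuccinimide, O=C1CCC(=O)N1Br
Why: Electrophilic aromatic bromination of ring A goes to C8, which is flanked by only one benzyl ether, in preference to C6 between two benzyloxy groups, the usual outcome for 5,7-di-O-benzyl flavan-3-ols.

Step 8
Reactants: 11 (2R,3S)-5,7-bis(benzyloxy)-2-[3,4-bis(benzyloxy)phenyl]-8-bromochroman-3-ol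
Product: 12 (2R,3S)-3,5,7-tris(benzyloxy)-2-[3,4-bis(benzyloxy)phenyl]-8-bromochromane
Conditions: NaH, BnBr, n-Bu4NI (cat.), DMF, 0 °C → rt
Reagents that add atoms: benzyl bromide, BrCc1ccccc1
Why: Williamson benzylation of the secondary alkoxide masks the only acidic proton before the halogen–lithium exchange, and C2 cannot epimerise because ring B carries no free phenol.

Step 9
Reactants: 13 7-hydroxy-4H-chromen-4-one
Product: 14 7-(benzyloxy)-4H-chromen-4-one
Conditions: BnBr, K2CO3, acetone, reflux
Reagents that add atoms: benzyl bromide, BrCc1ccccc1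
Why: Williamson etherification of the single, acidic vinylogous-acid phenol is straightforward.

Step 10
Reactants: 14 7-(benzyloxy)-4H-chromen-4-one; 15 [3,4-bis(benzyloxy)phenyl]boronic acid
Product: 16 (2S)-7-(benzyloxy)-2-[3,4-bis(benzyloxy)phenyl]chroman-4-one
Conditions: Pd(OCOCF3)2 (5 mol%), (R)-t-BuPyOx [(R)-4-tert-butyl-2-(pyridin-2-yl)-4,5-dihydrooxazole] (6 mol%), NH4PF6 (30 mol%), H2O (5 equiv), ClCH2CH2Cl, 60 °C
Reagents that add atoms: none
Why: Asymmetric 1,4-addition of an arylboronic acid to a chromone (Hayashi–Miyaura type, cationic divalent palladium–pyridinooxazoline catalyst) sets C2 by ligand-controlled aryl transfer, and protonation of the palladium enolate releases the flavanone without base that could open the ring.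

Step 11
Reactants: 16 (2S)-7-(benzyloxy)-2-[3,4-bis(benzyloxy)phenyl]chroman-4-one
Product: 17 (2S)-7-(benzyloxy)-2-[3,4-bis(benzyloxy)phenyl]-2H-chromen-4-yl trifluoromethanesulfonate
Conditions: N-(5-chloropyridin-2-yl)bis(trifluoromethanesulfonimide), KN(SiMe3)2, THF, −78 °C (base added last)
Reagents that add atoms: N-(5-chloropyridin-2-yl)bis(trifluoromethanesulfonimide), O=S(=O)(N(c1ccc(Cl)cn1)S(=O)(=O)C(F)(F)F)C(F)(F)F
Why: Kinetic enolisation at −78 °C in the presence of the triflating agent should trap the enolate as the enol triflate before β-elimination of the ring oxygen, and C2 is not touched, so its configuration is kept.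

Step 12
Reactants: 12 (2R,3S)-3,5,7-tris(benzyloxy)-2-[3,4-bis(benzyloxy)phenyl]-8-bromochromane; 17 (2S)-7-(benzyloxy)-2-[3,4-bis(benzyloxy)phenyl]-2H-chromen-4-yl trifluoromethanesulfonate
Product: 20 (2R,3S)-3,5,7-tris(benzyloxy)-2-[3,4-bis(benzyloxy)phenyl]-8-[(2S)-7-(benzyloxy)-2-[3,4-bis(benzyloxy)phenyl]-2H-chromen-4-yl]chromane, via aryllithium 18 (not isolated), via arylzinc chloride 19 (not isolated)
Conditions: n-BuLi, THF, −78 °C; ZnCl2, −78 °C → rt; then 17, Pd2(dba)3 (2.5 mol%), SPhos (10 mol%), THF, 60 °C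
Reagents that add atoms: none
Why: Bromine–lithium exchange, transmetalation to zinc and Negishi coupling (zerovalent palladium with a bulky biaryl phosphine) should join the doubly ortho-substituted arylzinc to the alkenyl triflate without touching any stereocentre or benzyl ether.

Step 13
Reactants: 20 (2R,3S)-3,5,7-tris(benzyloxy)-2-[3,4-bis(benzyloxy)phenyl]-8-[(2S)-7-(benzyloxy)-2-[3,4-bis(benzyloxy)phenyl]-2H-chromen-4-yl]chromane
Product: 21 (2R,3S)-2-(3,4-dihydroxyphenyl)-8-[(2S,4S)-2-(3,4-dihydroxyphenyl)-7-hydroxychroman-4-yl]chroman-3,5,7-triol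
Conditions: H2 (1 atm), Pd(OH)2/C, THF–MeOH, rt
Reagents that add atoms: none
Why: Heterogeneous hydrogenation should deliver hydrogen to C3=C4 from the face opposite the C2 aryl group, which sets C4 cis to it (4S), while the same catalyst cleaves all eight benzyl ethers by hydrogenolysis.

**Compound list**
1 | 2,4,6-trihydroxybenzaldehyde | O=Cc1c(O)cc(O)cc1O | starting material
2 | 4,6-bis(benzyloxy)-2-hydroxybenzaldehyde | O=Cc1c(O)cc(OCc2ccccc2)cc1OCc1ccccc1 | intermediate
3 | 3,5-bis(benzyloxy)-2-(hydroxymethyl)phenol | OCc1c(O)cc(OCc2ccccc2)cc1OCc1ccccc1 | intermediate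
4 | 3,4-bis(benzyloxy)benzaldehyde | O=Cc1ccc(OCc2ccccc2)c(OCc2ccccc2)c1 | starting material
5 | 1,2-bis(benzyloxy)-4-ethynylbenzene | C#Cc1ccc(OCc2ccccc2)c(OCc2ccccc2)c1 | intermediate
6 | (E)-[2-[3,4-bis(benzyloxy)phenyl]ethenyl]chlorodiisopropylsilane | Cl[Si](/C=C/c1ccc(OCc2ccccc2)c(OCc2ccccc2)c1)(C(C)C)C(C)C | intermediate
7 | (E)-[2-[3,4-bis(benzyloxy)phenyl]ethenyl]diisopropylsilanol | O[Si](/C=C/c1ccc(OCc2ccccc2)c(OCc2ccccc2)c1)(C(C)C)C(C)C | intermediate
8 | 3,5-bis(benzyloxy)-6-methylidenecyclohexa-2,4-dien-1-one (ortho-quinone methide) | C=C1C(=O)C=C(OCc2ccccc2)C=C1OCc1ccccc1 | intermediate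
9 | [(2R,3S)-5,7-bis(benzyloxy)-2-[3,4-bis(benzyloxy)phenyl]-3,4-dihydro-2H-chromen-3-yl]diisopropylsilanol | c1c(OCc2ccccc2)cc(OCc2ccccc2)c2c1O[C@H](c1ccc(OCc3ccccc3)c(OCc3ccccc3)c1)[C@@H]([Si](O)(C(C)C)C(C)C)C2 | intermediate
10 | (2R,3S)-5,7-bis(benzyloxy)-2-[3,4-bis(benzyloxy)phenyl]chroman-3-ol | c1c(OCc2ccccc2)cc(OCc2ccccc2)c2c1O[C@H](c1ccc(OCc3ccccc3)c(OCc3ccccc3)c1)[C@@H](O)C2 | intermediate
11 | (2R,3S)-5,7-bis(benzyloxy)-2-[3,4-bis(benzyloxy)phenyl]-8-bromochroman-3-ol | Brc1c(OCc2ccccc2)cc(OCc2ccccc2)c2c1O[C@H](c1ccc(OCc3ccccc3)c(OCc3ccccc3)c1)[C@@H](O)C2 | intermediate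
12 | (2R,3S)-3,5,7-tris(benzyloxy)-2-[3,4-bis(benzyloxy)phenyl]-8-bromochromane | Brc1c(OCc2ccccc2)cc(OCc2ccccc2)c2c1O[C@H](c1ccc(OCc3ccccc3)c(OCc3ccccc3)c1)[C@@H](OCc1ccccc1)C2 | intermediate
13 | 7-hydroxy-4H-chromen-4-one | O=c1ccoc2cc(O)ccc12 | starting material
14 | 7-(benzyloxy)-4H-chromen-4-one | O=c1ccoc2cc(OCc3ccccc3)ccc12 | intermediate
15 | [3,4-bis(benzyloxy)phenyl]boronic acid | OB(O)c1ccc(OCc2ccccc2)c(OCc2ccccc2)c1 | starting material
16 | (2S)-7-(benzyloxy)-2-[3,4-bis(benzyloxy)phenyl]chroman-4-one | c1ccccc1COc1ccc2c(c1)O[C@H](c1ccc(OCc3ccccc3)c(OCc3ccccc3)c1)CC2=O | intermediate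
17 | (2S)-7-(benzyloxy)-2-[3,4-bis(benzyloxy)phenyl]-2H-chromen-4-yl trifluoromethanesulfonate | c1ccccc1COc1ccc2c(c1)O[C@H](c1ccc(OCc3ccccc3)c(OCc3ccccc3)c1)C=C2OS(=O)(=O)C(F)(F)F | intermediate
18 | [(2R,3S)-3,5,7-tris(benzyloxy)-2-[3,4-bis(benzyloxy)phenyl]chroman-8-yl]lithium | [Li]c1c(OCc2ccccc2)cc(OCc2ccccc2)c2c1O[C@H](c1ccc(OCc3ccccc3)c(OCc3ccccc3)c1)[C@@H](OCc1ccccc1)C2 | intermediate
19 | chloro[(2R,3S)-3,5,7-tris(benzyloxy)-2-[3,4-bis(benzyloxy)phenyl]chroman-8-yl]zinc | Cl[Zn]c1c(OCc2ccccc2)cc(OCc2ccccc2)c2c1O[C@H](c1ccc(OCc3ccccc3)c(OCc3ccccc3)c1)[C@@H](OCc1ccccc1)C2 | intermediate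
20 | (2R,3S)-3,5,7-tris(benzyloxy)-2-[3,4-bis(benzyloxy)phenyl]-8-[(2S)-7-(benzyloxy)-2-[3,4-bis(benzyloxy)phenyl]-2H-chromen-4-yl]chromane | c1ccccc1COc1ccc2c(c1)O[C@H](c1ccc(OCc3ccccc3)c(OCc3ccccc3)c1)C=C2c1c(OCc2ccccc2)cc(OCc2ccccc2)c2c1O[C@H](c1ccc(OCc3ccccc3)c(OCc3ccccc3)c1)[C@@H](OCc1ccccc1)C2 | intermediate
21 | (2R,3S)-2-(3,4-dihydroxyphenyl)-8-[(2S,4S)-2-(3,4-dihydroxyphenyl)-7-hydroxychroman-4-yl]chroman-3,5,7-triol | Oc1ccc2c(c1)O[C@H](c1ccc(O)c(O)c1)C[C@@H]2c1c(O)cc(O)c2c1O[C@H](c1ccc(O)c(O)c1)[C@@H](O)C2 | target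

**Totals and risks**
Total step count: 13. Longest linear sequence: 8 steps (1, 2, 5, 6, 7, 8, 12, 13; the branch 3, 4, 5, 6, 7, 8, 12, 13 is equally long).

Step 5 (proposed new method). What may go wrong: insufficient discrimination of the two alkene faces by the phosphate; loss of silicon from the developing β-silyl benzylic cation (ipso substitution or acid-induced ring opening) in place of ring closure; self-condensation of the quinone methide on the electron-rich ring A. The fallback uses known reaction types and sets out from 3 and 5. Acid-promoted or thermal [4+2] cycloaddition of the quinone methide 8 with the aryl alkyne 5 still forms O1–C2 and C3–C4 and should give 5,7-bis(benzyloxy)-2-[3,4-bis(benzyloxy)phenyl]-4H-chromene F1. Asymmetric hydroboration of this trisubstituted enol ether with monoisopinocampheylborane (from (+)-α-pinene, the antipode chosen by analogy with 1-arylcycloalkenes; THF, −25 °C) should place boron on C3 and hydrogen on C2 of one face, giving [(2S,3S)-5,7-bis(benzyloxy)-2-[3,4-bis(benzyloxy)phenyl]chroman-3-yl](isopinocampheyl)borane F2. Oxidation with NaOH/H2O2 with retention comes back to the route at 10, so the oxidation of the β-aryloxy silane in step 6 is bypassed as well.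

Step 13. What may go wrong: hydrogen delivery to the wrong face of C3=C4 (2,4-trans series), or hydrogenolysis of the allylic and benzylic C2–O1 bond before the alkene is saturated; both faults would surface only at the unprotected polyphenol stage, where separation is hard. The fallback sets out from 20 and separates the two events. Ionic hydrogenation (Et3SiH, CF3CO2H, CH2Cl2, −40 °C) protonates C3, and axial hydride delivery to the 4-aryl-flavan-4-yl cation should leave both aryl groups equatorial. This gives (2R,3S)-3,5,7-tris(benzyloxy)-2-[3,4-bis(benzyloxy)phenyl]-8-[(2S,4S)-7-(benzyloxy)-2-[3,4-bis(benzyloxy)phenyl]chroman-4-yl]chromane F5, which is purified at the benzyl ether stage. Hydrogenolysis (H2, Pd(OH)2/C) then comes back to the route at 21.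

Step 12. What may go wrong: slow transmetalation or reductive elimination at the doubly ortho-substituted arylzinc, protonation of the organometallic (loss of the C8 handle), or metalation of benzylic positions during the exchange. The fallback sets out from 16 and 10 and replaces the cross-coupling by a cationic C4–C8 bond formation. NaBH4 reduction of 16 should give (2S,4S)-7-(benzyloxy)-2-[3,4-bis(benzyloxy)phenyl]chroman-4-ol F3. Ionisation with BF3·OEt2 (CH2Cl2, −40 °C) in the presence of excess 10 should alkylate the nucleophilic C8 and, after separation of the C4 epimers at the benzyl ether stage, give (2R,3S)-5,7-bis(benzyloxy)-2-[3,4-bis(benzyloxy)phenyl]-8-[(2S,4S)-7-(benzyloxy)-2-[3,4-bis(benzyloxy)phenyl]chroman-4-yl]chroman-3-ol F4. Hydrogenolysis (H2, Pd(OH)2/C) comes back to the route at 21; steps 7, 8 and 11 are not needed on this path.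

**Further compounds**
F1 | step 5 | 5,7-bis(benzyloxy)-2-[3,4-bis(benzyloxy)phenyl]-4H-chromene | c1c(OCc2ccccc2)cc(OCc2ccccc2)c2c1OC(c1ccc(OCc3ccccc3)c(OCc3ccccc3)c1)=CC2
F2 | step 5 | [(2S,3S)-5,7-bis(benzyloxy)-2-[3,4-bis(benzyloxy)phenyl]chroman-3-yl](isopinocampheyl)borane | C[C@H]1[C@H](B[C@H]3Cc4c(OCc5ccccc5)cc(OCc5ccccc5)cc4O[C@@H]3c3ccc(OCc4ccccc4)c(OCc4ccccc4)c3)C[C@@H]2C[C@H]1C2(C)C
F3 | step 12 | (2S,4S)-7-(benzyloxy)-2-[3,4-bis(benzyloxy)phenyl]chroman-4-ol | c1ccccc1COc1ccc2c(c1)O[C@H](c1ccc(OCc3ccccc3)c(OCc3ccccc3)c1)C[C@@H]2O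
F4 | step 12 | (2R,3S)-5,7-bis(benzyloxy)-2-[3,4-bis(benzyloxy)phenyl]-8-[(2S,4S)-7-(benzyloxy)-2-[3,4-bis(benzyloxy)phenyl]chroman-4-yl]chroman-3-ol | c1ccccc1COc1ccc2c(c1)O[C@H](c1ccc(OCc3ccccc3)c(OCc3ccccc3)c1)C[C@@H]2c1c(OCc2ccccc2)cc(OCc2ccccc2)c2c1O[C@H](c1ccc(OCc3ccccc3)c(OCc3ccccc3)c1)[C@@H](O)C2
F5 | step 13 | (2R,3S)-3,5,7-tris(benzyloxy)-2-[3,4-bis(benzyloxy)phenyl]-8-[(2S,4S)-7-(benzyloxy)-2-[3,4-bis(benzyloxy)phenyl]chroman-4-yl]chromane | c1ccccc1COc1ccc2c(c1)O[C@H](c1ccc(OCc3ccccc3)c(OCc3ccccc3)c1)C[C@@H]2c1c(OCc2ccccc2)cc(OCc2ccccc2)c2c1O[C@H](c1ccc(OCc3ccccc3)c(OCc3ccccc3)c1)[C@@H](OCc1ccccc1)C2
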